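## Structural features

The target is a flavone: the benzo ring A is fused along the C4a–C8a bond to the 4-pyranone ring C, and ring C carries the 3,4-dihydroxyphenyl ring B through the single bond C2–C1'. There is no stereocentre, so the problem is one of regiochemistry among five phenolic oxygens: O5, O6 and O7 on three adjacent carbons of ring A, and O3' and O4' on ring B. Only O6, the middle oxygen of the ring A triol, bears the hydrogen sulfate. The fragile parts are the aryl sulfate monoester (lost in acid, stable to base, very polar), the catechol of ring B and the pyrogallol-like ring A (oxidised by air once deprotonated), and ring C, which opens in hot strong alkali. The real difficulty is that O6 is the least acidic and most crowded oxygen of ring A: ordinary sulfating agents go first to O7 and O4', while O5 is tied up in a hydrogen bond to the C4 carbonyl. The key step uses two facts about ring A. First, O6 and O7 sit on the neighbouring carbons C6 and C7, so one sulfuryl unit can bridge them in a five-membered 1,3,2-dioxathiole 2,2-dioxide ring fused to ring A. Second, O7 (para to C4a) and O5 (ortho to C4a) are conjugated with the C4 carbonyl whereas O6 (meta to C4a) is not, so when the ring is opened O7 leaves as the phenoxide and O6 keeps the sulfur.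

## Logic of the disconnections

12 is traced back to 11 by putting acyl groups back on O3' and O4'; the bonds concerned are the two ester C–O bonds of ring B. The cut is made there because the ring B catechol would itself be bridged by a sulfuryl reagent and must be masked while sulfur is introduced. The mask has to come off in base, the one medium in which an aryl sulfate monoanion is safe. The forward step therefore needs a saponification that leaves the S–O6 bond alone and excludes air.

11 is traced back to 10 by re-forming the S–O7 bond. This turns the hard problem (put sulfur on the least reactive oxygen) into an easier one (decide which of two S–O bonds of a strained ring breaks), and the answer no longer depends on which oxygen was attacked first. The demand on the forward step is that hydroxide attacks sulfur, not an ester or ring C, and that O7 rather than O6 is expelled.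

10 is traced back to 8 and 9 by cutting the O6–S and O7–S bonds. This removes the only heteroatom ring that is not part of the flavone and leaves a triol and a one-sulfur reagent. The forward step must deliver exactly one sulfuryl unit, close the five-membered ring in preference to intermolecular diester formation, and leave C8 and ring B untouched. In 8 the 5-hydroxyl is left free on purpose: its hydrogen bond makes it the slowest nucleophile, and a ring across O5 and O6 would open to the same 6-sulfate.

8 is traced back to 7 by restoring three O–CH3 bonds on ring A. Methyl ethers are the ring A masks that survive alkali, hot iodine in DMSO and hydrogenolysis, and they are present in a commercial ketone. The forward step must cleave all three ethers, the electron-poor 7-methoxy included, without cleaving the two aryl esters; this is why the esters are pivalates.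

7 is traced back to 5 and 6 by cutting the two acyl–oxygen bonds. Ring B is unmasked and re-masked at this point because no ester survives the aldol base and no benzyl ether survives BBr3. The forward acylation has no selectivity problem, since 5 has only two free hydroxyls.

5 is traced back to 4 by restoring two benzyl–oxygen bonds. Benzyl ethers carry ring B through the two ring-forming steps. The forward hydrogenolysis must not reduce the C2–C3 double bond.

4 is traced back to 3 by cutting the O1–C2 bond and removing the C2–C3 unsaturation. Ring C is thereby opened to an acyclic enone with the phenol oxygen already ortho to the carbonyl. The forward step has to close the six-membered ring, not the five-membered aurone, and oxidise it in the same operation.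

3 is traced back to 1 and 2 by cutting the Cα=Cβ double bond, which later becomes C3–C2. This divides the skeleton into a ring A ketone that already has all four oxygens in place and a ring B aldehyde, both commercial. The forward condensation only needs a non-enolisable aldehyde and a single enolisable methyl group, which is the case.

## Other disconnections considered

Alternative 1: The cut is the C4a–C8a bond of ring A, so ring A is built from the sugar 2-deoxy-D-glucose A1 instead of being bought as an arene. In the forward direction the derived 5-enopyranoside A2 would be treated with catalytic Hg(OCOCF3)2 in aqueous acetone. Oxymercuration of the enol ether, loss of methanol to an α-mercurio ketone bearing an aldehyde, and intramolecular aldol addition would close the carbocycle to cyclohexanone A3.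
- In favour: the carbocyclization is a dependable named reaction. The three future ring A oxygens arrive in three different forms (ketone for O5, benzoate for O6, benzyl ether for O7), so O6 is singled out from the start. On this point, and on precedent for the key step, the alternative is better than the chosen plan, which relies on an untested rate difference.
- Against: A3 is a saturated ring whose sugar-derived stereocentres must all be erased. Aromatization needs oxidation of the carbinol and a further dehydrogenation, and the benzyloxy group β to both carbonyls would be expected to leave first, aromatizing the ring with loss of the C7 oxygen. After that C4 must still be attached at C4a and rings C and B built, and a mercury salt must be handled.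
- Comparison: on structure, it spends chirality on an achiral aromatic target, whereas the chosen plan starts from an arene with all four ring A oxygens in place. On mechanism, its key step is safer but the aromatization after it is less safe than any step of the chosen plan. On step economy, it would need roughly twice the seven steps proposed here.

Alternative 2: The cut is the C8a–O1 bond of ring C. In the forward direction diketone A4, with only O6 free on ring A, would be oxidised at a carbon anode in a fluorinated alcohol. The phenol would give a phenoxonium ion, the enol oxygen of the diketone would attack the position para to the hydroxyl (C8a), and loss of a proton would give flavone A5.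
- In favour: A5 has exactly one free hydroxyl, O6, so sulfation with SO3·pyridine and hydrogenolysis would finish the synthesis with the sulfate site fixed by protecting groups. This is better than the chosen plan, where the site is fixed by leaving-group ability. The oxidation needs no chemical oxidant and no oxygen at C8a beforehand.
- Against: the differentiation of O6 is moved into the preparation of A4 from a 2,3,4-trioxygenated acetophenone, where the middle oxygen would have to be the one left unalkylated. A5 is a para-alkoxyphenol and so is easier to oxidise than A4, which invites over-oxidation to quinone-type products. The benzyl ethers and the electron-rich ring B are further oxidisable sites.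
- Comparison: on structure, both plans keep ring A aromatic throughout, so they are equal. On mechanism, both key steps lack direct precedent on a flavone and carry comparable risk. On step economy, it would be about equal or one to two steps longer once the differentiated ketone is counted.

Alternative 3: The cuts are the C8a–O1 and C4a–C4 bonds. In the forward direction CsF would release a 3,4,5-trioxygenated aryne from silyl triflate A6, and arylpropiolic acid A7 would add through its carboxylate oxygen to the aryne carbon remote from the flanking benzyloxy group. The aryl anion formed next to that group would take the acyl group from oxygen, giving the o-hydroxyaryl ynone A8. Ring C would then need a 6-endo-dig closure, followed by removal of the methoxymethyl group, sulfation of the freed O6 and hydrogenolysis.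
- In favour: it is the most convergent plan, forming two bonds to ring A in one step, and on convergence it is better than the chosen plan. The regiochemistry of the insertion is supported by the inductive effect of the neighbouring ether. O6 is again marked by its own protecting group, which is better than the chosen plan on certainty of the sulfate position.
- Against: A6 is a pentasubstituted arene that itself takes several steps. Propiolic acids can decarboxylate or add nucleophiles at the triple bond under fluoride. The ynone can close to the five-membered aurone instead of the flavone. The acid needed to remove the methoxymethyl group must be applied before the sulfate is present.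
- Comparison: on structure, equal (aromatic building blocks throughout). On mechanism, its key step belongs to a known reaction class, which is better than the chosen key step, but it leaves ring C still to be closed. On step economy, the longest linear sequence would be similar but the total count clearly higher.

Key step: step 6

Remark: sulfate monoesters are drawn as neutral hydrogen sulfates; in solution each would exist as its sodium salt, and 12 would be brought to the drawn protonation state only by the final cold acidification.

Check of structures: the ring A pattern was re-derived from the flavone numbering (C4a, C5, C6, C7, C8, C8a). The precursor and product of the key step are 8 and 10 as listed below, and no formula needed correction.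

## Route

Step 1
Reactants: 1 6-hydroxy-2,3,4-trimethoxyacetophenone; 2 3,4-bis(benzyloxy)benzaldehyde
Product: 3 (E)-3-[3,4-bis(benzyloxy)phenyl]-1-(6-hydroxy-2,3,4-trimethoxyphenyl)prop-2-en-1-one
Conditions: KOH (50% aq), EtOH, rt; then HCl (aq) to pH 3, 0 °C
Reagents that add atoms: none
Why: Claisen–Schmidt condensation: the potassium enolate of the methyl ketone adds to the non-enolisable aldehyde and E1cB loss of water gives the conjugated enone in its thermodynamic E geometry; any flavanone formed by oxa-Michael closure can be carried along, because step 2 oxidises both.

Step 2
Reactants: 3 (E)-3-[3,4-bis(benzyloxy)phenyl]-1-(6-hydroxy-2,3,4-trimethoxyphenyl)prop-2-en-1-one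
Product: 4 3',4'-bis(benzyloxy)-5,6,7-trimethoxyflavone
Conditions: I2 (10 mol %), DMSO, 120 °C
Reagents that add atoms: none
Why: Iodine-catalysed oxidative cyclisation of a 2'-hydroxychalcone: 6-endo oxa-Michael addition of the phenol forms the O1–C2 bond, α-iodination and loss of HI introduce the C2–C3 double bond, and DMSO reoxidises HI to I2; with only catalytic iodine the aryl methyl and benzyl ethers should survive.

Step 3
Reactants: 4 3',4'-bis(benzyloxy)-5,6,7-trimethoxyflavone
Product: 5 3',4'-dihydroxy-5,6,7-trimethoxyflavone
Conditions: H2 (1 atm), 10% Pd/C, THF–MeOH, rt
Reagents that add atoms: none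
Why: Catalytic hydrogenolysis of the two benzyl aryl ethers; the C2–C3 double bond is a vinylogous ester conjugated with two arenes and should not be reduced at atmospheric pressure, and the methyl ethers are inert.

Step 4
Reactants: 5 3',4'-dihydroxy-5,6,7-trimethoxyflavone; 6 pivaloyl chloride
Product: 7 5,6,7-trimethoxy-3',4'-bis(pivaloyloxy)flavone
Conditions: PivCl (2.5 equiv), Et3N, DMAP (cat.), CH2Cl2, 0 °C → rt
Reagents that add atoms: pivaloyl chloride (6), CC(C)(C)C(=O)Cl
Why: DMAP-catalysed O-acylation of the only two free hydroxyls; pivalates are chosen because their hindered carbonyl resists acyl transfer to neighbouring phenoxides and the Lewis acid of step 5, yet is removed by hydroxide at the end.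

Step 5
Reactants: 7 5,6,7-trimethoxy-3',4'-bis(pivaloyloxy)flavone
Product: 8 5,6,7-trihydroxy-3',4'-bis(pivaloyloxy)flavone
Conditions: BBr3 (8 equiv), CH2Cl2, −78 °C → rt; H2O, 0 °C
Reagents that add atoms: none
Why: BBr3 ether cleavage: each methoxy oxygen forms a boron adduct and bromide attacks the methyl carbon (SN2), the chelated 5-methoxy first and the electron-poor 7-methoxy last. An aryl pivalate offers bromide no alkyl carbon and only a hindered acyl carbon, so the ring B esters should survive, and the low temperature avoids acid-induced opening and reclosure of ring C.

Step 6
Reactants: 8 5,6,7-trihydroxy-3',4'-bis(pivaloyloxy)flavone; 9 sulfuryl chloride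
Product: 10 5-hydroxy-3',4'-bis(pivaloyloxy)flavone 6,7-cyclic sulfate
Conditions: SO2Cl2 (1.0 equiv, slow addition), pyridine (2.5 equiv), THF–CH2Cl2 (dilute), −78 → −20 °C; filtration and evaporation without water
Reagents that add atoms: sulfuryl chloride (9), O=S(=O)(Cl)Cl
Why: Proposed new method: pyridine deprotonates the most acidic phenol, the 7-hydroxyl (para to C4a and so conjugated with the C4 carbonyl), whose oxygen attacks the sulfur of 9 with loss of chloride to give the 7-O-chlorosulfate, and the neighbouring 6-hydroxyl then displaces the second chloride at the same sulfur. The closest known reaction types are the conversion of catechol into its cyclic sulfate with SO2Cl2 and pyridine and the low-temperature formation of aryl chlorosulfates from phenols, neither of which has been shown on a 5,6,7-trihydroxyflavone. The one ring closed is the five-membered 1,3,2-dioxathiole 2,2-dioxide, formed by a 5-exo-tet-type substitution at tetrahedral sulfur in which O6 enters in line with the departing chloride, which lies outside the ring. No stereocentre is created. The step needs site selectivity among three hydroxyls and must stop at one sulfuryl unit: acidity places the first S–O bond on O7, ring size directs the second to O6 and not to the hydrogen-bonded O5, and one equivalent of 9 added slowly at −78 °C under dilution disfavours bis-chlorosulfates and intermolecular diesters. Ring B cannot react because both of its oxygens are pivaloylated, and the bulky esters should not migrate to the ring A phenoxides under pyridine. Low temperature and the presence of base also disfavour electrophilic chlorination at C8 and oxidation of the triol. Should the ring close across O5 and O6 instead, the opening in step 7 would still leave the sulfur on O6.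

Step 7
Reactants: 10 5-hydroxy-3',4'-bis(pivaloyloxy)flavone 6,7-cyclic sulfate
Product: 12 target, via 6-sulfate bis-pivalate 11 (not isolated)
Conditions: NaHCO3 (aq), THF, 0 °C; then NaOH (aq, degassed), Ar, 0 °C → rt; HCl (aq) to pH 2, 0 °C; C18 desalting
Reagents that add atoms: water, O
Why: Proposed new method: hydroxide adds to the strained sulfur of 10 to give a trigonal-bipyramidal species in which the ring spans one apical and one equatorial site; the apical ring oxygen that leaves should be the better phenoxide, O7 (para to C4a, a vinylogous carboxylate), so the sulfate stays on the non-conjugated O6. The closest known reaction type is the fast alkaline hydrolysis of catechol cyclic sulfate to catechol monosulfate, which has not been used to fix a sulfate position on an unsymmetrical flavone. NaOH then saponifies the two aryl pivalates without touching the sulfate monoanion, which resists hydroxide, and brief cold acidification protonates the phenols and the sulfate.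

## Compound list

1 | 6-hydroxy-2,3,4-trimethoxyacetophenone | CC(=O)c1c(O)cc(OC)c(OC)c1OC | starting material
2 | 3,4-bis(benzyloxy)benzaldehyde | O=Cc1ccc(OCc2ccccc2)c(OCc2ccccc2)c1 | starting material
3 | (E)-3-[3,4-bis(benzyloxy)phenyl]-1-(6-hydroxy-2,3,4-trimethoxyphenyl)prop-2-en-1-one | O=C(/C=C/c1ccc(OCc2ccccc2)c(OCc2ccccc2)c1)c1c(O)cc(OC)c(OC)c1OC | intermediate
4 | 3',4'-bis(benzyloxy)-5,6,7-trimethoxyflavone | O=c1cc(-c2ccc(OCc3ccccc3)c(OCc3ccccc3)c2)oc2cc(OC)c(OC)c(OC)c12 | intermediate
5 | 3',4'-dihydroxy-5,6,7-trimethoxyflavone | O=c1cc(-c2ccc(O)c(O)c2)oc2cc(OC)c(OC)c(OC)c12 | intermediate
6 | pivaloyl chloride | CC(C)(C)C(=O)Cl | starting material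
7 | 5,6,7-trimethoxy-3',4'-bis(pivaloyloxy)flavone | O=c1cc(-c2ccc(OC(=O)C(C)(C)C)c(OC(=O)C(C)(C)C)c2)oc2cc(OC)c(OC)c(OC)c12 | intermediate
8 | 5,6,7-trihydroxy-3',4'-bis(pivaloyloxy)flavone | O=c1cc(-c2ccc(OC(=O)C(C)(C)C)c(OC(=O)C(C)(C)C)c2)oc2cc(O)c(O)c(O)c12 | intermediate
9 | sulfuryl chloride | O=S(=O)(Cl)Cl | starting material
10 | 5-hydroxy-3',4'-bis(pivaloyloxy)flavone 6,7-cyclic sulfate | O=c1cc(-c2ccc(OC(=O)C(C)(C)C)c(OC(=O)C(C)(C)C)c2)oc2cc3OS(=O)(=O)Oc3c(O)c12 | intermediate
11 | 5,7-dihydroxy-3',4'-bis(pivaloyloxy)flavone 6-(hydrogen sulfate) | O=c1cc(-c2ccc(OC(=O)C(C)(C)C)c(OC(=O)C(C)(C)C)c2)oc2cc(O)c(OS(=O)(=O)O)c(O)c12 | intermediate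
12 | 5,7,3',4'-tetrahydroxyflavone 6-(hydrogen sulfate) | O=c1cc(-c2ccc(O)c(O)c2)oc2cc(O)c(OS(=O)(=O)O)c(O)c12 | target

## Step count and least certain steps

Total step count: 7. Longest linear sequence: 7 steps (1 → 3 → 4 → 5 → 7 → 8 → 10 → 12); 2, 6 and 9 enter as purchased partners.

**Step 6 (key step).** Most likely failure: electrophilic chlorination at C8 or oxidation of the electron-rich triol by the reagent, and intermolecular sulfuryl transfer giving oligomeric diesters instead of ring closure. The ring A triol is a strong nucleophile at carbon as well as at oxygen, and the second substitution at sulfur must outrun a bimolecular reaction.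

Fallback, known chemistry only: setting out from 8, alkylation of the most acidic hydroxyl with BnBr and K2CO3 in acetone should give 7-benzyloxy-5,6-dihydroxy-3',4'-bis(pivaloyloxy)flavone F1. Sulfation with SO3·pyridine, to which the chelated 5-hydroxyl is inert, should give 7-benzyloxy-5-hydroxy-3',4'-bis(pivaloyloxy)flavone 6-(hydrogen sulfate) F2. Hydrogenolysis over Pd/C then comes back to the route at 11, which is taken through the NaOH stage of step 7.

**Step 7.** Most likely failure: departure of O6 instead of O7 from the pentacoordinate sulfur, if the difference in leaving-group ability is smaller than the conjugation argument suggests. Two lesser risks are air oxidation of the polyphenolate during saponification and loss of the sulfate during acidification.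

Fallback, known chemistry only: setting out from 8, allylation of the 7-hydroxyl (allyl bromide, K2CO3, DMF) should give 7-allyloxy-5,6-dihydroxy-3',4'-bis(pivaloyloxy)flavone F3. Sulfation with SO3·NMe3 and Et3N should give 7-allyloxy-5-hydroxy-3',4'-bis(pivaloyloxy)flavone 6-(hydrogen sulfate) F4. Treatment with Pd(PPh3)4 (zerovalent palladium) and K2CO3 in MeOH would remove the allyl group and methanolyse both pivalates in one flask, coming back to the route at 12 with no strongly alkaline aqueous stage.

**Step 5.** Most likely failure: acyl–oxygen cleavage of one or both pivalates during the long exposure to excess BBr3 needed for the slow 7-methoxy group, or incomplete demethylation if the reaction is stopped early to save the esters.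

Fallback: setting out from 5, the ring B mask would be changed to sulfonates, which have no Lewis-basic carbonyl. MsCl and Et3N should give 5,6,7-trimethoxy-3',4'-bis(methylsulfonyloxy)flavone F5, and BBr3 then 5,6,7-trihydroxy-3',4'-bis(methylsulfonyloxy)flavone F6. Sulfuryl transfer as in step 6 would give its 6,7-cyclic sulfate F7, and aqueous NaHCO3 would open it to 5,7-dihydroxy-3',4'-bis(methylsulfonyloxy)flavone 6-(hydrogen sulfate) F8. Warm aqueous NaOH would cleave the two aryl mesylates by the sulfene pathway, and cold acidification comes back to the route at 12.

**Step 2.** Most likely failure: ether cleavage by the HI formed at 120 °C, or iodination of ring A at C8, both consequences of running an electron-rich substrate hot in the presence of iodine.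

Fallback: setting out from 3, isomerisation with NaOAc in refluxing EtOH should give racemic 2-[3,4-bis(benzyloxy)phenyl]-5,6,7-trimethoxychroman-4-one F9 by oxa-Michael closure. Dehydrogenation with DDQ in refluxing dioxane comes back to the route at 4 without any iodine.

## Further compounds

F1 | step 6 | 7-benzyloxy-5,6-dihydroxy-3',4'-bis(pivaloyloxy)flavone | O=c1cc(-c2ccc(OC(=O)C(C)(C)C)c(OC(=O)C(C)(C)C)c2)oc2cc(OCc3ccccc3)c(O)c(O)c12
F2 | step 6 | 7-benzyloxy-5-hydroxy-3',4'-bis(pivaloyloxy)flavone 6-(hydrogen sulfate) | O=c1cc(-c2ccc(OC(=O)C(C)(C)C)c(OC(=O)C(C)(C)C)c2)oc2cc(OCc3ccccc3)c(OS(=O)(=O)O)c(O)c12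
F3 | step 7 | 7-allyloxy-5,6-dihydroxy-3',4'-bis(pivaloyloxy)flavone | O=c1cc(-c2ccc(OC(=O)C(C)(C)C)c(OC(=O)C(C)(C)C)c2)oc2cc(OCC=C)c(O)c(O)c12
F4 | step 7 | 7-allyloxy-5-hydroxy-3',4'-bis(pivaloyloxy)flavone 6-(hydrogen sulfate) | O=c1cc(-c2ccc(OC(=O)C(C)(C)C)c(OC(=O)C(C)(C)C)c2)oc2cc(OCC=C)c(OS(=O)(=O)O)c(O)c12
F5 | step 5 | 5,6,7-trimethoxy-3',4'-bis(methylsulfonyloxy)flavone | O=c1cc(-c2ccc(OS(C)(=O)=O)c(OS(C)(=O)=O)c2)oc2cc(OC)c(OC)c(OC)c12
F6 | step 5 | 5,6,7-trihydroxy-3',4'-bis(methylsulfonyloxy)flavone | O=c1cc(-c2ccc(OS(C)(=O)=O)c(OS(C)(=O)=O)c2)oc2cc(O)c(O)c(O)c12
F7 | step 5 | 5-hydroxy-3',4'-bis(methylsulfonyloxy)flavone 6,7-cyclic sulfate | O=c1cc(-c2ccc(OS(C)(=O)=O)c(OS(C)(=O)=O)c2)oc2cc3OS(=O)(=O)Oc3c(O)c12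
F8 | step 5 | 5,7-dihydroxy-3',4'-bis(methylsulfonyloxy)flavone 6-(hydrogen sulfate) | O=c1cc(-c2ccc(OS(C)(=O)=O)c(OS(C)(=O)=O)c2)oc2cc(O)c(OS(=O)(=O)O)c(O)c12
F9 | step 2 | 2-[3,4-bis(benzyloxy)phenyl]-5,6,7-trimethoxychroman-4-one (racemic) | O=C1CC(c2ccc(OCc3ccccc3)c(OCc3ccccc3)c2)Oc2cc(OC)c(OC)c(OC)c21
A1 | alternative 1 | 2-deoxy-D-glucose (pyranose form, anomeric centre open) | OC[C@H]1OC(O)C[C@@H](O)[C@@H]1O
A2 | alternative 1 | methyl 4-O-benzoyl-3-O-benzyl-2,6-dideoxy-α-D-threo-hex-5-enopyranoside | C=C1O[C@H](OC)C[C@@H](OCc2ccccc2)[C@@H]1OC(=O)c1ccccc1
A3 | alternative 1 | 2-benzoyloxy-3-benzyloxy-5-hydroxycyclohexanone (sugar-derived centres defined, carbinol centre as formed) | O=C1[C@@H](OC(=O)c2ccccc2)[C@H](OCc2ccccc2)CC(O)C1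
A4 | alternative 2 | 1-[2,4-bis(benzyloxy)-3-hydroxyphenyl]-3-[3,4-bis(benzyloxy)phenyl]propane-1,3-dione | O=C(CC(=O)c1ccc(OCc2ccccc2)c(OCc2ccccc2)c1)c1ccc(OCc2ccccc2)c(O)c1OCc1ccccc1
A5 | alternative 2 | 5,7,3',4'-tetrakis(benzyloxy)-6-hydroxyflavone | O=c1cc(-c2ccc(OCc3ccccc3)c(OCc3ccccc3)c2)oc2cc(OCc3ccccc3)c(O)c(OCc3ccccc3)c12
A6 | alternative 3 | 3,5-bis(benzyloxy)-4-(methoxymethoxy)-2-(trimethylsilyl)phenyl trifluoromethanesulfonate | C[Si](C)(C)c1c(OS(=O)(=O)C(F)(F)F)cc(OCc2ccccc2)c(OCOC)c1OCc1ccccc1
A7 | alternative 3 | 3-[3,4-bis(benzyloxy)phenyl]prop-2-ynoic acid | O=C(O)C#Cc1ccc(OCc2ccccc2)c(OCc2ccccc2)c1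
A8 | alternative 3 | 1-[2,4-bis(benzyloxy)-6-hydroxy-3-(methoxymethoxy)phenyl]-3-[3,4-bis(benzyloxy)phenyl]prop-2-yn-1-one | O=C(C#Cc1ccc(OCc2ccccc2)c(OCc2ccccc2)c1)c1c(O)cc(OCc2ccccc2)c(OCOC)c1OCc1ccccc1
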